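**Retrosynthetic overview**
1. The THF ring is formed last: acid removes the C6 silyl ether and the C6–OH opens a (9S,10S)-epoxide at C9 (transannular 5-exo, inversion).
2. The 15-membered carbocycle comes from ring-closing metathesis at C3=C4; the C1 ketone comes from oxidation of a crotylation carbinol.
3. The C10–C11 bond comes from addition of a (Z)-alkenylcerium (C4–C10) to an all-cis δ-lactone (C11–C15 plus C1–C3); the THP hemiketal forms in this step.
4. The lactone comes from an NHC-catalysed asymmetric oxo-[4+2] (new, sets C12/C13), a face-selective hydrogenation (C15) and a phosphoric-acid-catalysed crotylboration (C2).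
5. The C4–C10 piece comes from propargyl alcohol ((Z)-iodoalkene) and a phosphoric-acid-catalysed reverse prenylation (C6). Ring order: THP (lactone, then hemiketal), macrocycle, THF.

Numbering: C1–C15 are the carbocycle carbons of the target (C1 ketone, C2 CHMe, C3=C4, C5 CMe2, C6 and C9 the THF carbons, C10 CHOH, C11 hemiketal, C12 CH–O-acyl, C13 CHMe, C14 CH2, C15 CH–O).

Assumption: (E)-3-methylpent-2-enoic acid and both pinacol boronates are taken as commercial; the absolute sense of the TRIP and triazolium catalysts is assigned by analogy with standard substrates, and the antipodal catalyst would be used if the sense is reversed.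

**Route**

Step 1
Reactants: 1 prop-2-yn-1-ol
Product: 2 (Z)-3-iodo-2-methylprop-2-en-1-ol
Conditions: MeMgBr (2.2 equiv), CuI (10 mol%), THF/Et2O, −10 °C to rt; then I2, −40 °C
Reagents that add atoms: methylmagnesium bromide, C[Mg]Br; iodine, II
Why: Cu-catalysed anti-carbomagnesiation of the propargylic alkoxide gives a chelated (Z)-alkenylmagnesium, and iodinolysis with retention fixes the future C9=C10 Z geometry.

Step 2
Reactants: 2 (Z)-3-iodo-2-methylprop-2-en-1-ol
Product: 3 (Z)-3-bromo-1-iodo-2-methylprop-1-ene
Conditions: CBr4, PPh3, CH2Cl2, 0 °C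
Reagents that add atoms: carbon tetrabromide, BrC(Br)(Br)Br
Why: Appel bromination of a primary allylic alcohol proceeds without allylic transposition or change in alkene geometry.

Step 3
Reactants: 3 (Z)-3-bromo-1-iodo-2-methylprop-1-ene; 4 acetaldehyde N,N-dimethylhydrazone
Product: 5 (Z)-5-iodo-4-methylpent-4-enal
Conditions: 4, LDA, THF, 0 °C; then 3, −78 °C; aq. oxalic acid/Et2O, rt
Reagents that add atoms: water, O
Why: SN2 alkylation of the lithiated hydrazone (azaenolate alkylation) followed by hydrolysis gives the aldehyde; the vinyl iodide has no anti β-hydrogen and survives the base.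

Step 4
Reactants: 5 (Z)-5-iodo-4-methylpent-4-enal; 6 prenylboronic acid pinacol ester
Product: 7 (4S,7Z)-8-iodo-3,3,7-trimethylocta-1,7-dien-4-ol
Conditions: (R)-TRIP phosphoric acid (5 mol%), 4 Å MS, toluene, −30 °C
Reagents that add atoms: 6, CC(C)=CCB1OC(C)(C)C(C)(C)O1
Why: Chiral-phosphoric-acid-catalysed allylboration through a closed chair transition state; γ-attack of the prenyl unit builds the C5 quaternary carbon and sets C6 (S), the first stereocentre of this branch.

Step 5
Reactants: 7 (4S,7Z)-8-iodo-3,3,7-trimethylocta-1,7-dien-4-ol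
Product: 8 triethyl{[(4S,7Z)-8-iodo-3,3,7-trimethylocta-1,7-dien-4-yl]oxy}silane
Conditions: TESOTf, 2,6-lutidine, CH2Cl2, −78 to 0 °C
Reagents that add atoms: triethylsilyl triflate, CC[Si](CC)(CC)OS(=O)(=O)C(F)(F)F
Why: Silylation of the hindered secondary alcohol; the TES group keeps C6–OH out of the later oxidation and comes off in the final acid step.

Step 6
Reactants: 9 1,1-dimethoxypropan-2-one; 10 acetaldehyde
Product: 11 (E)-1,1-dimethoxypent-3-en-2-one
Conditions: LDA, THF, −78 °C; MeCHO; then MsCl, Et3N, DBU, 0 °C to rt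
Reagents that add atoms: none (both reactants numbered)
Why: Directed aldol at the only enolisable methyl followed by E1cB dehydration gives the E-enone.

Step 7 (key step)
Reactants: 11 (E)-1,1-dimethoxypent-3-en-2-one; 12 2-(benzyloxy)acetyl chloride
Product: 13 (3R,4R)-3-(benzyloxy)-6-(dimethoxymethyl)-4-methyl-3,4-dihydro-2H-pyran-2-one
Conditions: aminoindanol-derived N-mesityl triazolium chloride (10 mol%), i-Pr2NEt (2.5 equiv), 12 added over 4 h, toluene, 0 °C
Reagents that add atoms: 12, O=C(Cl)COCc1ccccc1
Why: Proposed new method: the carbene is acylated by 12 (directly or via benzyloxyketene) and deprotonated to a (Z)-α-benzyloxy azolium enolate, which undergoes an endo inverse-demand oxo-Diels–Alder reaction with the s-cis enone 11 (C12–C13 bond, then O–C11 acylation releasing the carbene) to give the cis C12-OBn/C13-Me lactone with face control from the indane wall; the closest known reaction is the NHC-catalysed enolate oxodiene [4+2] of α-chloroaldehydes with enones, here extended to an α-alkoxy enolate.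

Step 8
Reactants: 13
Product: 14 (3R,4R,6R)-6-(dimethoxymethyl)-3-hydroxy-4-methyltetrahydro-2H-pyran-2-one
Conditions: H2 (1 atm), Pd/C, EtOAc, rt
Reagents that add atoms: none (H2 only)
Why: Heterogeneous hydrogenation adds H2 to the enol-lactone face opposite the cis C12-OBn and C13-Me groups, setting C15 all-cis, with concurrent hydrogenolysis of the benzyl ether.

Step 9
Reactants: 14; 15 (E)-3-methylpent-2-enoic acid
Product: 16 (3R,4R,6R)-6-(dimethoxymethyl)-4-methyl-2-oxotetrahydro-2H-pyran-3-yl (E)-3-methylpent-2-enoate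
Conditions: EDC·HCl, DMAP (0.2 equiv), CH2Cl2, 0 °C to rt
Reagents that add atoms: 15, CC/C(C)=C/C(=O)O
Why: Steglich esterification of the only free hydroxyl installs the natural ester early; carbodiimide activation avoids the vinylketene pathway that scrambles β,β-disubstituted enoates.

Step 10
Reactants: 16
Product: 17 (3R,4R,6R)-6-formyl-4-methyl-2-oxotetrahydro-2H-pyran-3-yl (E)-3-methylpent-2-enoate
Conditions: TFA/H2O (9:1), CH2Cl2, 0 °C to rt; toluene azeotrope; used crude
Reagents that add atoms: water, O
Why: Acid hydrolysis of the dimethyl acetal; the lactone and enoate tolerate aqueous acid and C15 is not epimerised under non-basic conditions.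

Step 11
Reactants: 17; 18 (E)-crotylboronic acid pinacol ester
Product: 19 (3R,4R,6R)-6-[(1S,2S)-1-hydroxy-2-methylbut-3-en-1-yl]-4-methyl-2-oxotetrahydro-2H-pyran-3-yl (E)-3-methylpent-2-enoate
Conditions: (S)-TRIP phosphoric acid (5 mol%), 4 Å MS, toluene, −30 °C
Reagents that add atoms: 18, C/C=C/CB1OC(C)(C)C(C)(C)O1
Why: Phosphoric-acid-catalysed (E)-crotylboration via a chair transition state gives the anti C1-OH/C2-Me pair; catalyst control and the Cornforth preference of the α-oxy aldehyde both favour the face that gives C2 (S).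

Step 12
Reactants: 8; 19
Product: 20 hemiketal, (2R,3R,4R,6R)-2-hydroxy-6-[(1S,2S)-1-hydroxy-2-methylbut-3-en-1-yl]-4-methyl-2-[(1Z,5S)-2,6,6-trimethyl-5-(triethylsilyloxy)octa-1,7-dien-1-yl]tetrahydro-2H-pyran-3-yl (E)-3-methylpent-2-enoate
Conditions: 8 (1.3 equiv), t-BuLi (2.1 equiv), Et2O, −78 °C; CeCl3, THF, −78 °C; then 19 pre-treated with MeMgBr (1.0 equiv, −78 °C); AcOH quench at −78 °C
Reagents that add atoms: none
Why: Li–I exchange with retention, transmetalation to the weakly basic alkenylcerium and 1,2-addition to the lactone (more electrophilic than the hindered enoate) give a stable lactol alkoxide, so there is no over-addition; the C11 hemiketal settles in the anomerically favoured natural configuration.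

Step 13
Reactants: 20
Product: 21 epoxide of 20 at C9=C10 (9S,10S; C11 now formally S by CIP, geometry unchanged)
Conditions: D-fructose-derived Shi ketone (30 mol%), Oxone, K2CO3, n-Bu4NHSO4, MeCN/DMM/aq. borate–EDTA buffer (pH about 9.5), 0 °C
Reagents that add atoms: Oxone (KHSO5), [K+].[O-]S(=O)(=O)OO
Why: Shi epoxidation transfers oxygen stereospecifically through a spiro transition state to the only electron-rich trisubstituted alkene (terminal vinyls and the enoate are inert); the spiro model that gives (R,R)-epoxides from trans- and trisubstituted alkenes predicts the (9S,10S) face here.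

Step 14
Reactants: 21
Product: 22 macrocyclic epoxy alcohol (15-membered ring, 3E; C1 (S)-OH, C2 (S), C6 (S)-OTES, 9S,10S-epoxide, C12 R, C13 R, C15 R)
Conditions: Hoveyda–Grubbs II (15 mol%), 1,4-benzoquinone (30 mol%), toluene (1 mM), 80 °C
Reagents that add atoms: none (ethylene lost)
Why: Ring-closing metathesis of the two terminal vinyl groups; the E alkene flanked by C2 and the C5 quaternary carbon is the thermodynamic product, and benzoquinone suppresses Ru–H alkene migration.

Step 15
Reactants: 22
Product: 23 macrocyclic epoxy ketone (C1 ketone; C2 S)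
Conditions: Dess–Martin periodinane, NaHCO3, CH2Cl2, 0 °C to rt
Reagents that add atoms: none
Why: Dess–Martin oxidation of the only free secondary alcohol under buffered, non-basic conditions, so the C2 α-stereocentre and the β,γ-alkene are not disturbed.

Step 16
Reactants: 23
Product: 24 tonantzitlolone A
Conditions: HF·pyridine, THF/pyridine, 0 °C to rt; then PPTS (cat.), CH2Cl2, rt if the epoxy alcohol persists
Reagents that add atoms: none
Why: Acid removes the TES group and the freed C6–OH opens the protonated epoxide at the tertiary C9 (transannular 5-exo-tet, inversion), giving C9 (R), retaining C10 (S)-OH and closing the cis-THF.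

**Compound list**
1 | prop-2-yn-1-ol | C#CCO | starting material
2 | (Z)-3-iodo-2-methylprop-2-en-1-ol | OC/C(C)=C\I | intermediate
3 | (Z)-3-bromo-1-iodo-2-methylprop-1-ene | BrC/C(C)=C\I | intermediate
4 | acetaldehyde N,N-dimethylhydrazone | CC=NN(C)C | starting material
5 | (Z)-5-iodo-4-methylpent-4-enal | O=CCC/C(C)=C\I | intermediate
6 | prenylboronic acid pinacol ester | CC(C)=CCB1OC(C)(C)C(C)(C)O1 | starting material
7 | (4S,7Z)-8-iodo-3,3,7-trimethylocta-1,7-dien-4-ol | I\C=C(C)/CC[C@H](O)C(C)(C)C=C | intermediate
8 | TES ether of 7 | I\C=C(C)/CC[C@H](O[Si](CC)(CC)CC)C(C)(C)C=C | intermediate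
9 | 1,1-dimethoxypropan-2-one | CC(=O)C(OC)OC | starting material
10 | acetaldehyde | CC=O | starting material
11 | (E)-1,1-dimethoxypent-3-en-2-one | C/C=C/C(=O)C(OC)OC | intermediate
12 | 2-(benzyloxy)acetyl chloride | O=C(Cl)COCc1ccccc1 | starting material
13 | (3R,4R)-3-(benzyloxy)-6-(dimethoxymethyl)-4-methyl-3,4-dihydro-2H-pyran-2-one | COC(OC)C1=C[C@@H](C)[C@@H](OCc2ccccc2)C(=O)O1 | intermediate
14 | (3R,4R,6R)-6-(dimethoxymethyl)-3-hydroxy-4-methyltetrahydro-2H-pyran-2-one | COC(OC)[C@H]1C[C@@H](C)[C@@H](O)C(=O)O1 | intermediate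
15 | (E)-3-methylpent-2-enoic acid | CC/C(C)=C/C(=O)O | starting material
16 | acetal lactone ester (see Step 9) | CC/C(C)=C/C(=O)O[C@@H]1[C@H](C)C[C@H](C(OC)OC)OC1=O | intermediate
17 | aldehyde lactone ester (see Step 10) | CC/C(C)=C/C(=O)O[C@@H]1[C@H](C)C[C@H](C=O)OC1=O | intermediate
18 | (E)-crotylboronic acid pinacol ester | C/C=C/CB1OC(C)(C)C(C)(C)O1 | starting material
19 | homoallylic alcohol lactone (see Step 11) | CC/C(C)=C/C(=O)O[C@@H]1[C@H](C)C[C@H]([C@@H](O)[C@@H](C)C=C)OC1=O | intermediate
20 | coupled (Z)-alkenyl hemiketal (see Step 12) | CC/C(C)=C/C(=O)O[C@@H]1[C@H](C)C[C@H]([C@@H](O)[C@@H](C)C=C)O[C@]1(O)/C=C(C)\CC[C@H](O[Si](CC)(CC)CC)C(C)(C)C=C | intermediate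
21 | (9S,10S)-epoxy hemiketal | CC/C(C)=C/C(=O)O[C@@H]1[C@H](C)C[C@H]([C@@H](O)[C@@H](C)C=C)O[C@]1(O)[C@H]1O[C@@]1(C)CC[C@H](O[Si](CC)(CC)CC)C(C)(C)C=C | intermediate
22 | macrocyclic epoxy alcohol (RCM product) | CC/C(C)=C/C(=O)O[C@@H]1[C@H](C)C[C@H]2O[C@]1(O)[C@H]1O[C@@]1(C)CC[C@H](O[Si](CC)(CC)CC)C(C)(C)/C=C/[C@H](C)[C@@H]2O | intermediate
23 | macrocyclic epoxy ketone | CC/C(C)=C/C(=O)O[C@@H]1[C@H](C)C[C@H]2O[C@]1(O)[C@H]1O[C@@]1(C)CC[C@H](O[Si](CC)(CC)CC)C(C)(C)/C=C/[C@H](C)C2=O | intermediate
24 | tonantzitlolone A | CC/C(C)=C/C(=O)O[C@@H]1[C@H](C)C[C@H]2O[C@]1(O)[C@@H](O)[C@@]1(C)CC[C@H](O1)C(C)(C)/C=C/[C@H](C)C2=O | target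

**Totals**
Total steps: 16. Longest linear sequence: 11 (Steps 6–11, then 12–16); the other branch is 10 (Steps 1–5, then 12–16).

**Three steps most likely to fail**
1. Step 7 (proposed new NHC oxo-[4+2]). Risks are ketene dimerisation, low reactivity of the β-methyl enone and erosion of cis selectivity. Fallback with known chemistry: build the same C11–C15 lactone linearly from citral. Iminium-catalysed Hantzsch-ester transfer hydrogenation gives (R)-citronellal (C13); proline/nitrosobenzene α-aminoxylation sets C12; after alkene ozonolysis a second α-aminoxylation sets C15; oxidation and lactonisation follow. This is roughly four steps longer.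
2. Step 14 (RCM at a neopentyl alkene next to an α-branched centre). Fallback: re-cut the macrocycle at C5–C6 and close it by an intramolecular Nozaki–Hiyama (CrCl2) reverse-prenylation of a C6 aldehyde with a C3 allylic bromide. γ-Attack forms the quaternary C5 and the E-C3=C4 alkene in one step; C6 is then corrected by oxidation and CBS reduction if needed.
3. Step 13 (catalyst-controlled epoxidation of a hindered Z-alkene beside a base-sensitive α-acyloxy hemiketal).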